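Start with the easy step: starting material turns into target, and one number should say how long that takes.

| flask | starting material | temperature | time | remark |
|---|---|---|---|---|
| midnight | 0.23 M | 0 °C | 8.0 min |  |
| dusk | 0.23 M | 50 °C | 8.0 min |  |
| dawn | 0.23 M |  | 8.0 min | at 0 °C until 2.5 min, from then on at 50 °C |
| noon | 0.23 M | 25 °C | 8.0 min |  |

    starting material → target, rate k1*[starting material]/(1 + ([starting material]/sat1)) (sat1 = 3.0 mM, k1 = 2.1 min⁻¹, Ea1 = 77.0 kJ mol⁻¹)
    target ⇌ isomer of the product (K2 = 0.82, k2 = 0.051 min⁻¹, Ea2 = 96.0 kJ mol⁻¹, ΔH2 = −29.0 kJ mol⁻¹)
    target → over-reaction product (k3 = 0.0033 min⁻¹, Ea3 = 85.0 kJ mol⁻¹)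
    (constants at 25 °C)

- the list of constants is for 25 °C, to be carried to other temperatures by the activation energies and enthalpies

- the flask that comes out highest in amount of target, in percent of the starting material charged, or "all alike" when all lie within 1.5 percentage points (midnight / dusk / dawn / noon / all alike)
- target at the end, in percent of the starting material charged, midnight
- target at the end, in percent of the starting material charged, dusk
- target at the end, in percent of the starting material charged, dawn
- target at the end, in percent of the starting material charged, noon

Treat the first step as first order. Its lifetime at 25 °C is 0.476 min, far shorter than 8.0 min, so noon should finish early.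

Doubt that. Look at the denominator of the rate law at the charge:

denominator = 77.7

The step is saturated, with [starting material] at 0.23 M against a sat of 3.0 mM. The rate stays near the rate constant times sat: zero order. So lifetimes mislead here. Divide the charge by the saturated rate instead:

noon: 36.5 min

Call this charge over saturated rate the clearing time. Carry the rate constant by its activation energy:

midnight: rate constant 0.122 min⁻¹, clearing time 627 min

dusk: rate constant 23.2 min⁻¹, clearing time 3.30 min

While the step stays saturated, time over clearing time estimates the share converted. Midnight should reach 1.28 % and noon 21.9 %. Dawn should use 0.399 % of its charge while cold, then clear at about 5.79 min.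

Object again: the step loses saturation near the end. Reckon that tail at dusk:

tail = 0.187 min

That is much shorter than the dusk clearing time, so drop it.

Object once more: cleared is not yet target. At dusk, step two has a forward constant of 1.02 min⁻¹, and its relaxation lifetime is

0.244 min

This is shorter than the clearing time. So take the hot pool as equilibrated, with a target share of 75.1 %. The third step, at 0.0468 min⁻¹, drains that pool at 0.0352 min⁻¹.

Product forms evenly during clearing, so find its mean age at the end:

dusk: age 6.35 min, target 60.1 %

dawn: age 3.86 min, target 65.6 %

At noon step two is still far from equilibrium. Charge it its forward constant over a mean age of 4.00 min, which gives a target of 17.4 %. At midnight its relaxation half-life of 5.53 h is longer than 8.0 min, so keep the converted share as target. Commit to dawn.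

The forecast names dawn, with 1.25 % at midnight, 60 % at dusk, 65.5 % at dawn and 18 % at noon, on the ground that the “first step is saturated, so it runs at a nearly constant rate”.

The simulation puts dawn highest, with 1.25 % at midnight, 59.9 % at dusk, 65.3 % at dawn and 18.0 % at noon, against the 17.4 % reckoned for noon.

The saturation term is the main reason midnight stays low: struck out, it lifts midnight's target from 1.25 % to 62.0 %. Noon's clearing time gave 21.9 %, and noon converted 21.6 %. Carry the clearing time to the midnight flask run at 15 °C: it becomes 107 min, so 8.0 min should convert 7.48 %, and that neighbour ends with target at 6.96 %, isomer of the product at 0.367 % and over-reaction product at 0.0285 %.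

The constants belong to no real substance, and the outcome is calculated.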